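The data come from a simulation with made-up constants.

Follow the Q.

common to all: Q 0.050 M

| charge | Z | temperature | remark | time |
|---|---|---|---|---|
| spring | 2.5 equiv | 20 °C | run made earlier |  |
| dawn | 4 equiv | 38 °C | run made earlier |  |
| north-west | 1.80 equiv | 50 °C |  | 3.0 min |
| north | 1.80 equiv | 25 °C |  | 3.0 min |

- spring (time / min: D / %, Q / %): 1.00: 3, 80; 2.00: 10, 66; 4.00: 25, 47; 6.00: 37, 39; 8.00: 45, 29
- dawn (time / min: D / %, Q / %): 0.333: 7, 72; 0.667: 20, 50; 0.833: 27, 45; 1.50: 47, 28; 2.50: 67, 13; 4.00: 77, 7

(each reading ± 1.5 percentage points)

* which flask leads in amount of D, in percent of the Q charged ("all alike" within 1.5 percentage points) (north-west / north / all alike)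
* how much D is there at the end, in percent of the Q charged: north-west
* how much D is there at the end, in percent of the Q charged: north



- The bench rule for a reagent in excess, the pseudo-first-order view, holds [Z] at its charged value. The fraction of Q left is then exp(−τ), and we count by τ, the clock, which is the rate constant times charged [Z] times time.
- We read the constant from the first reading of each run, with Z taken at its charge. Spring gives a reading of 1.79 M⁻¹ min⁻¹ and dawn 4.93 M⁻¹ min⁻¹, both carrying the scatter.
- We let the constant grow by a fixed factor per degree, which gives 2.37 M⁻¹ min⁻¹ for north and, by a longer extrapolation, 9.71 M⁻¹ min⁻¹ for north-west.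
- The north-west clock τ 2.62 stands well ahead of the north clock 0.639. Our rule therefore leaves Q at 7.26% in north-west and 52.8% in north.
- The border lies in the ratio of the charges, 0.556 Q per Z. If each Q that reacts takes one Z, the rule's own conversion spends 51.5% of the Z in north-west and 26.2% in north.
- So we trust north roughly, and in north-west we expect Q well above the rule. If the step to D takes a Z as well, full conversion asks 1.11 of the Z charge, more than the flask holds.
- The forecast has north-west leading, with D at 64% (54% to 73%) there and 20% (15% to 25%) in north, holding that in north-west “the second step is fast”.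
- The flasks give D at 40.0% in north-west and 15.5% in north, so north-west leads. The main reason for the low D of north is the time allowed: after 30.0 min that flask holds D at 57.9%, against 15.5% at 3.0 min.

    D ⇌ L (K = 4.10, k = 0.00361 s⁻¹, Ea = 92.0 kJ mol⁻¹, ΔH = 0 kJ mol⁻¹)
    Z + E → D (k = 0.316 M⁻¹ s⁻¹, Ea = 48.0 kJ mol⁻¹)
    Q + Z → E (k = 0.171 M⁻¹ s⁻¹, Ea = 47.0 kJ mol⁻¹)
    (constants at 50 °C)

- At the end Q stands at 58.8% in north against the rule's 52.8%, but at 23.9% in north-west against 7.26%, with Z down to 26.5% of its charge. Holding Z at its charge lifts the D of north-west from 40.0% to 62.3%, so the depletion of Z is one part of the shortfall. A further flask, like north but with 0.20 M of Q, runs at the same equivalents on a clock of 2.56, close to the 2.62 of north-west, and ends with Q at 25.3%.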